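**Retrosynthetic overview**
1. Target 17 comes from fluoride desilylation of TBS ether 16, which is the condensation product of 2-aminoimidazole 13 and purchased 1-methylparabanic acid 14 (C–N bond).
2. The 2-amino group of 13 comes from C2 lithiation, azide transfer and azide reduction on silyl ether 10.
3. The (R)-carbinol, the only stereocentre, is set by ketoreductase reduction of aryl imidazolyl ketone 8.
4. Ketone 8 comes from 4,5-diiodo-1-methylimidazole 1 by two regioselective I/Mg exchanges, each trapped with 4-methoxybenzaldehyde 2: first at C5 (then deoxygenation), then at C4 (then oxidation).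
5. No ring is formed: the imidazole and the imidazolidinetrione are bought preformed; the imidazole is substituted at C5, then C4, then C2, and the second ring is attached last.

Assumption: the (R)-selective enzyme for step 5 is picked from a commercial panel of engineered ketoreductases by screening against ketone 8, with ee checked by chiral HPLC and configuration by Mosher esters.

**Route**

Step 1
Reactants: 1 4,5-diiodo-1-methyl-1H-imidazole; 2 4-methoxybenzaldehyde
Product: 4 rac-(4-iodo-1-methyl-1H-imidazol-5-yl)(4-methoxyphenyl)methanol, via imidazol-5-ylmagnesium bromide 3 (not isolated)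
Conditions: EtMgBr (1.05 equiv), THF, 0 °C → rt; then 2, rt; H2O quench
Reagents that add atoms: none
Why: Iodine–magnesium exchange is selective for C5, the position next to N-methyl, and the Grignard reagent 3 adds to the aldehyde (halogen–metal exchange/Grignard addition); the racemic carbinol is removed in step 2.

Step 2
Reactants: 4 rac-(4-iodo-1-methyl-1H-imidazol-5-yl)(4-methoxyphenyl)methanol
Product: 5 4-iodo-5-(4-methoxybenzyl)-1-methyl-1H-imidazole
Conditions: Et3SiH, TFA, CH2Cl2, 0 °C → rt
Reagents that add atoms: none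
Why: Ionic hydrogenation: TFA ionises the p-methoxybenzylic alcohol to a stabilised cation that Et3SiH reduces, and the C4 iodide is untouched.

Step 3
Reactants: 5 4-iodo-5-(4-methoxybenzyl)-1-methyl-1H-imidazole; 2 4-methoxybenzaldehyde
Product: 7 rac-[5-(4-methoxybenzyl)-1-methyl-1H-imidazol-4-yl](4-methoxyphenyl)methanol, via imidazol-4-ylmagnesium chloride 6 (not isolated)
Conditions: i-PrMgCl·LiCl (1.1 equiv), THF, 0 °C → rt; then 2, 0 °C → rt; H2O quench
Reagents that add atoms: none
Why: The remaining C4 iodide undergoes I/Mg exchange and Grignard reagent 6 adds to the aldehyde (Grignard addition); the carbinol is made racemic on purpose because it is oxidised next.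

Step 4
Reactants: 7 rac-[5-(4-methoxybenzyl)-1-methyl-1H-imidazol-4-yl](4-methoxyphenyl)methanol
Product: 8 [5-(4-methoxybenzyl)-1-methyl-1H-imidazol-4-yl](4-methoxyphenyl)methanone
Conditions: MnO2 (10 equiv), CH2Cl2, rt
Reagents that add atoms: none
Why: MnO2 oxidises the doubly activated (benzylic and heterobenzylic) alcohol to the ketone and leaves the diarylmethane CH2 alone (selective benzylic alcohol oxidation).

Step 5
Reactants: 8 [5-(4-methoxybenzyl)-1-methyl-1H-imidazol-4-yl](4-methoxyphenyl)methanone
Product: 9 (R)-[5-(4-methoxybenzyl)-1-methyl-1H-imidazol-4-yl](4-methoxyphenyl)methanol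
Conditions: ketoreductase (engineered NADPH-dependent alcohol dehydrogenase, (R)-selective), NADP+ (cat.), i-PrOH (20% v/v), KH2PO4/K2HPO4 buffer pH 7.0, DMSO (10% v/v), 30 °C, 24 h
Reagents that add atoms: none
Why: Asymmetric biocatalytic ketone reduction: the ketoreductase binds the two different aryl groups in separate pockets and delivers hydride from NADPH (regenerated by isopropanol) to the Si face of the carbonyl, which sets the (R)-carbinol in high ee.

Step 6
Reactants: 9 (R)-[5-(4-methoxybenzyl)-1-methyl-1H-imidazol-4-yl](4-methoxyphenyl)methanol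
Product: 10 4-[(R)-(tert-butyldimethylsilyloxy)(4-methoxyphenyl)methyl]-5-(4-methoxybenzyl)-1-methyl-1H-imidazole
Conditions: TBSCl, imidazole, DMF, rt → 40 °C
Reagents that add atoms: tert-butyldimethylsilyl chloride (TBSCl), CC(C)(C)[Si](C)(C)Cl
Why: O-silylation under non-acidic conditions masks the hydroxyl before the organolithium step and does not touch the C–O bond, so the configuration is retained.

Step 7
Reactants: 10 4-[(R)-(tert-butyldimethylsilyloxy)(4-methoxyphenyl)methyl]-5-(4-methoxybenzyl)-1-methyl-1H-imidazole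
Product: 12 2-azido-4-[(R)-(tert-butyldimethylsilyloxy)(4-methoxyphenyl)methyl]-5-(4-methoxybenzyl)-1-methyl-1H-imidazole, via 2-lithioimidazole 11 (not isolated)
Conditions: n-BuLi (1.05 equiv), THF, −78 °C, 30 min; then TsN3, −78 °C → rt
Reagents that add atoms: tosyl azide (TsN3), Cc1ccc(cc1)S(=O)(=O)N=[N+]=[N-]
Why: C2–H is the kinetically most acidic site of a 1-methylimidazole, so directed lithiation gives 11, which takes an azide group from tosyl azide (electrophilic azide transfer); at −78 °C with one equivalent of base the C–H at the silyloxy stereocentre is not deprotonated.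

Step 8
Reactants: 12 2-azido-4-[(R)-(tert-butyldimethylsilyloxy)(4-methoxyphenyl)methyl]-5-(4-methoxybenzyl)-1-methyl-1H-imidazole
Product: 13 4-[(R)-(tert-butyldimethylsilyloxy)(4-methoxyphenyl)methyl]-5-(4-methoxybenzyl)-1-methyl-1H-imidazol-2-amine
Conditions: H2 (1 atm), 10% Pd/C, EtOAc, rt
Reagents that add atoms: none
Why: Catalytic hydrogenation of the azide to the amine with loss of nitrogen is far faster than hydrogenolysis of the benzylic silyl ether in EtOAc at 1 atm.

Step 9
Reactants: 13 4-[(R)-(tert-butyldimethylsilyloxy)(4-methoxyphenyl)methyl]-5-(4-methoxybenzyl)-1-methyl-1H-imidazol-2-amine; 14 1-methylimidazolidine-2,4,5-trione (1-methylparabanic acid)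
Product: 16 4-({4-[(R)-(tert-butyldimethylsilyloxy)(4-methoxyphenyl)methyl]-5-(4-methoxybenzyl)-1-methyl-1H-imidazol-2-yl}amino)-1-methyl-1H-imidazole-2,5-dione, via O-trimethylsilyl imidate 15 (not isolated)
Conditions: 14 (1.5 equiv), BSA [N,O-bis(trimethylsilyl)acetamide], MeCN, rt, 1 h; then 13, toluene, 110 °C
Reagents that add atoms: none
Why: BSA turns 14 into silyl imidate 15, whose C4 is attacked by the exocyclic 2-amino group in an addition–elimination (amidine-forming condensation) that expels the silyloxy group, the established way to the naamidine-type aminoimidazoledione.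

Step 10
Reactants: 16 4-({4-[(R)-(tert-butyldimethylsilyloxy)(4-methoxyphenyl)methyl]-5-(4-methoxybenzyl)-1-methyl-1H-imidazol-2-yl}amino)-1-methyl-1H-imidazole-2,5-dione
Product: 17 4-({4-[(R)-hydroxy(4-methoxyphenyl)methyl]-5-(4-methoxybenzyl)-1-methyl-1H-imidazol-2-yl}amino)-1-methyl-1H-imidazole-2,5-dione (target)
Conditions: Bu4NF, AcOH (1:1), THF, 0 °C → rt
Reagents that add atoms: none
Why: Buffered fluoride desilylation cleaves the Si–O bond and not the C–O bond, so the (R)-configuration is kept, and the acetic acid buffer protects the base-sensitive imidazoledione.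

**Compound list**
1 | 4,5-diiodo-1-methyl-1H-imidazole | Cn1cnc(I)c1I | starting material
2 | 4-methoxybenzaldehyde | COc1ccc(C=O)cc1 | starting material
3 | (4-iodo-1-methyl-1H-imidazol-5-yl)magnesium bromide | Cn1cnc(I)c1[Mg]Br | intermediate
4 | rac-(4-iodo-1-methyl-1H-imidazol-5-yl)(4-methoxyphenyl)methanol | COc1ccc(C(O)c2c(I)ncn2C)cc1 | intermediate
5 | 4-iodo-5-(4-methoxybenzyl)-1-methyl-1H-imidazole | COc1ccc(Cc2c(I)ncn2C)cc1 | intermediate
6 | [5-(4-methoxybenzyl)-1-methyl-1H-imidazol-4-yl]magnesium chloride | COc1ccc(Cc2c([Mg]Cl)ncn2C)cc1 | intermediate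
7 | rac-[5-(4-methoxybenzyl)-1-methyl-1H-imidazol-4-yl](4-methoxyphenyl)methanol | COc1ccc(Cc2c(C(O)c3ccc(OC)cc3)ncn2C)cc1 | intermediate
8 | [5-(4-methoxybenzyl)-1-methyl-1H-imidazol-4-yl](4-methoxyphenyl)methanone | COc1ccc(Cc2c(C(=O)c3ccc(OC)cc3)ncn2C)cc1 | intermediate
9 | (R)-[5-(4-methoxybenzyl)-1-methyl-1H-imidazol-4-yl](4-methoxyphenyl)methanol | COc1ccc(Cc2c([C@H](O)c3ccc(OC)cc3)ncn2C)cc1 | intermediate
10 | 4-[(R)-(tert-butyldimethylsilyloxy)(4-methoxyphenyl)methyl]-5-(4-methoxybenzyl)-1-methyl-1H-imidazole | COc1ccc(Cc2c([C@H](O[Si](C)(C)C(C)(C)C)c3ccc(OC)cc3)ncn2C)cc1 | intermediate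
11 | 2-lithio derivative of 10 (lithium at C2 of the imidazole, (R)-silyl ether unchanged) | COc1ccc(Cc2c([C@H](O[Si](C)(C)C(C)(C)C)c3ccc(OC)cc3)nc([Li])n2C)cc1 | intermediate
12 | 2-azido-4-[(R)-(tert-butyldimethylsilyloxy)(4-methoxyphenyl)methyl]-5-(4-methoxybenzyl)-1-methyl-1H-imidazole | COc1ccc(Cc2c([C@H](O[Si](C)(C)C(C)(C)C)c3ccc(OC)cc3)nc(N=[N+]=[N-])n2C)cc1 | intermediate
13 | 4-[(R)-(tert-butyldimethylsilyloxy)(4-methoxyphenyl)methyl]-5-(4-methoxybenzyl)-1-methyl-1H-imidazol-2-amine | COc1ccc(Cc2c([C@H](O[Si](C)(C)C(C)(C)C)c3ccc(OC)cc3)nc(N)n2C)cc1 | intermediate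
14 | 1-methylimidazolidine-2,4,5-trione (1-methylparabanic acid) | CN1C(=O)NC(=O)C1=O | starting material
15 | 1-methyl-4-(trimethylsilyloxy)-1H-imidazole-2,5-dione | CN1C(=O)N=C(O[Si](C)(C)C)C1=O | intermediate
16 | 4-({4-[(R)-(tert-butyldimethylsilyloxy)(4-methoxyphenyl)methyl]-5-(4-methoxybenzyl)-1-methyl-1H-imidazol-2-yl}amino)-1-methyl-1H-imidazole-2,5-dione | COc1ccc(Cc2c([C@H](O[Si](C)(C)C(C)(C)C)c3ccc(OC)cc3)nc(NC3=NC(=O)N(C)C3=O)n2C)cc1 | intermediate
17 | 4-({4-[(R)-hydroxy(4-methoxyphenyl)methyl]-5-(4-methoxybenzyl)-1-methyl-1H-imidazol-2-yl}amino)-1-methyl-1H-imidazole-2,5-dione | COc1ccc(Cc2c([C@H](O)c3ccc(OC)cc3)nc(NC3=NC(=O)N(C)C3=O)n2C)cc1 | target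

**Totals**
Total step count: 10. Longest linear sequence: 10 steps (1 → 17); 2 and 14 are purchased and enter directly.

**Steps most likely to fail, and fallbacks**

Step 5. The ketone carries two bulky, electron-rich aryl groups, so a panel enzyme may give low conversion or insufficient (R)-selectivity. The fallback sets out from 5 and comes back at 9. Grignard reagent 6, made from 5 as in step 3, is quenched with DMF to give 5-(4-methoxybenzyl)-1-methyl-1H-imidazole-4-carbaldehyde F1. A catalytic enantioselective aryl transfer to F1 then forms the C–C bond and the stereocentre together and gives 9. Its conditions are 4-methoxyphenylboronic acid premixed with ZnEt2, 10 mol% of a chiral amino alcohol ligand (the enantiomer of 3-exo-morpholinoisoborneol that leads to the (R)-alcohol), toluene, 0 °C. Steps 3 to 5 fall away.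

Step 7. Butyllithium could also deprotonate the benzylic C–H at the silyloxy carbon, which would racemise it or trigger silyl migration, and the azide transfer can stall at the triazene stage. The fallback sets out from 10 and comes back at 13. NBS (1.0 equiv) in THF at −78 → 0 °C in the dark brominates the only free ring carbon and gives 2-bromo-4-[(R)-(tert-butyldimethylsilyloxy)(4-methoxyphenyl)methyl]-5-(4-methoxybenzyl)-1-methyl-1H-imidazole F2. A Buchwald–Hartwig coupling with benzophenone imine (Pd2(dba)3, t-BuBrettPhos, NaOt-Bu, toluene, 90 °C) gives N-(diphenylmethylidene)-4-[(R)-(tert-butyldimethylsilyloxy)(4-methoxyphenyl)methyl]-5-(4-methoxybenzyl)-1-methyl-1H-imidazol-2-amine F3. Transimination with NH2OH·HCl/NaOAc in MeOH at rt releases 13. This avoids both the organolithium and the azide.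

Step 10. The aminoimidazoledione is sensitive to basic fluoride, and the carbinol between two electron-rich rings ionises easily. The fallback sets out from 13 and comes back at 17. Bu4NF in THF at rt removes the silyl group at the amine stage and gives (R)-[2-amino-5-(4-methoxybenzyl)-1-methyl-1H-imidazol-4-yl](4-methoxyphenyl)methanol F4. Condensation with 14 and excess BSA as in step 9 (through 15) gives 4-({5-(4-methoxybenzyl)-4-[(R)-(4-methoxyphenyl)(trimethylsilyloxy)methyl]-1-methyl-1H-imidazol-2-yl}amino)-1-methyl-1H-imidazole-2,5-dione F5, the transient O-trimethylsilyl ether of the target. This labile ether is cleaved with catalytic K2CO3 in MeOH at 0 °C to give 17, so the finished imidazoledione never meets fluoride.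

**Further compounds**
F1 | step 5 | 5-(4-methoxybenzyl)-1-methyl-1H-imidazole-4-carbaldehyde | COc1ccc(Cc2c(C=O)ncn2C)cc1
F2 | step 7 | 2-bromo-4-[(R)-(tert-butyldimethylsilyloxy)(4-methoxyphenyl)methyl]-5-(4-methoxybenzyl)-1-methyl-1H-imidazole | COc1ccc(Cc2c([C@H](O[Si](C)(C)C(C)(C)C)c3ccc(OC)cc3)nc(Br)n2C)cc1
F3 | step 7 | N-(diphenylmethylidene)-4-[(R)-(tert-butyldimethylsilyloxy)(4-methoxyphenyl)methyl]-5-(4-methoxybenzyl)-1-methyl-1H-imidazol-2-amine | COc1ccc(Cc2c([C@H](O[Si](C)(C)C(C)(C)C)c3ccc(OC)cc3)nc(N=C(c3ccccc3)c3ccccc3)n2C)cc1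
F4 | step 10 | (R)-[2-amino-5-(4-methoxybenzyl)-1-methyl-1H-imidazol-4-yl](4-methoxyphenyl)methanol | COc1ccc(Cc2c([C@H](O)c3ccc(OC)cc3)nc(N)n2C)cc1
F5 | step 10 | 4-({5-(4-methoxybenzyl)-4-[(R)-(4-methoxyphenyl)(trimethylsilyloxy)methyl]-1-methyl-1H-imidazol-2-yl}amino)-1-methyl-1H-imidazole-2,5-dione | COc1ccc(Cc2c([C@H](O[Si](C)(C)C)c3ccc(OC)cc3)nc(NC3=NC(=O)N(C)C3=O)n2C)cc1
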